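The numbers in the tables stem from a simulated flask for an exercise.

**Bench note.** Whoever takes this bench: solid substrate is dissolving in the flask, and the dissolved starting material goes on to ring, open dimer and side product. Keep it closed and stirred until the reading. Don't add solid: at 20.0 h the thinner south run reads 34 % ring, more than the 17 % of the north run.

| flask | solid substrate | remark | time |
|---|---|---|---|
| south | 0.067 M | run made earlier |  |
| north | 0.15 M | run made earlier |  |
| flask | 0.10 M |  | 15 h |

| run | time / h | ring / % | starting material / % |
|---|---|---|---|
| south | 2.50 | 4 | 11 |
| south | 6.00 | 18 | 15 |
| south | 12.0 | 31 | 12 |
| south | 20.0 | 34 | 0 |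
| north | 1.33 | 1 | 5 |
| north | 3.00 | 4 | 6 |
| north | 8.00 | 7 | 6 |
| north | 20.0 | 17 | 9 |

(standard deviation of a reading: 2 percentage points)

- ring at 15 h, in percent of the solid substrate charged
- concentration of starting material in solution at 15 h, in percent of saturation

- in percentages every species weighs as the solid substrate in it: one open dimer or side product counts as two
- as a solid, counted per litre of solution: solid substrate
- the earlier runs were read with a standard deviation of 2 percentage points
- steps under discussion: starting material -> ring; 2 starting material -> open dimer; solid substrate <-> starting material; starting material + ring -> side product
- at the start none of the solid substrate is in solution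
- starting material means what is dissolved; the solid is not counted in it

**The feed.** Read the south run: starting material still stands at 12 % at 12.0 h and at 0 % by 20.0 h, so take the solid as lasting about 12.0 h. Its charge of 0.067 M over that time gives a feed of 5.58 mM h⁻¹, the solid dissolved per litre and hour.

**Your reading.** Divide this flask's charge by the feed: my reckoning gives its solid 17.9 h, longer than 15 h, so expect solid still in the flask when you come. The dissolved level looks alike in both runs, which fits a ceiling or a balance of feed against use; my reckoning doesn't choose.

**The forecast.** It gives 21 % ring and 85 % of saturation, saying “the solution should be near saturation”.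

**The result.** The flask gives 23.2 % ring and 16.3 % of saturation.

    starting material → ring (k = 0.320 h⁻¹)
    2 starting material → open dimer (k = 4.40 M⁻¹ h⁻¹)
    solid substrate ⇌ starting material, rate k3*(cs3 - [starting material]) while solid is left; crystals form when [starting material] > cs3 (solubility = 0.0520 M, k = 0.120 h⁻¹)
    starting material + ring → side product (k = 10.0 M⁻¹ h⁻¹)

**Feed again.** At 15.0 h this flask makes starting material at 0.983 of the rate it uses it up, each step taken net, close to a steady state, and it holds 21.9 % solid where the feed reckons 16.2 %. For a flask charged with 0.025 M the same feed reckons the solid gone in 4.48 h, sooner than 15 h, and at 15.0 h that flask holds 0 % solid and 53.9 % ring.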